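The benzene ring is numbered C1' (bridge CH2), C2' (OH), C3' (prenyl), C4' (OH), C5' (acyl), C6' (OMe). The acyl carbon C5' lies between the free hydroxyl at C4' and the methoxy at C6', which is the ortho-hydroxy ketone flanked by OMe that a 3-methoxyaryne gives on inserting into the C–O bond of a carboxylic acid.
Retrosynthetic cuts: (a) C1'–CH2 and CH2–C3 of the pyranone (methylene bridge from an iminium one-carbon unit); (b) the prenyl terminus (cross-metathesis) and C3'–CH2 (Claisen shift from the C4' oxygen); (c) C4'–O and C5'–C(=O) (aryne insertion); (d) C2'–O (C–H borylation/oxidation of a commercial silyl triflate).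
Forward: the benzene ring is bought and dressed in steps 1–7; the pyranone ring, the only ring made, arises in step 9 from 3-pentanone and malonyl dichloride; the two halves are joined last through the bridge carbon.
Stereochemistry: the single stereocentre is bought as (R)-2-methylbutanoic acid and carried through unchanged; all later steps avoid conditions that enolise the ketone.

Key step: step 3

Assumption: silyl triflate 1 and enantiopure acid 6 are purchased, so the optical purity of the target rests on that of 6; enol ether 14 is a mixture of double-bond isomers, which is without consequence.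

Step 1
Reactants: 1 3-methoxy-2-(trimethylsilyl)phenyl trifluoromethanesulfonate; 2 bis(pinacolato)diboron
Product: 4 5-hydroxy-3-methoxy-2-(trimethylsilyl)phenyl trifluoromethanesulfonate, via aryl pinacolboronate 3 (not isolated)
Conditions: [Ir(OMe)(cod)]2 (1.5 mol %), 4,4'-di-tert-butyl-2,2'-bipyridine (3 mol %), cyclohexane, 80 °C; volatiles removed; NaBO3·4H2O, THF/H2O, rt; aq. NH4Cl work-up
Reagents that add atoms: sodium perborate (NaBO3, used as the tetrahydrate), [Na+].[O-]OB=O
Why: Iridium-catalysed aromatic C–H borylation is governed by sterics, and in the 1,2,3-trisubstituted ring of 1 only C5 has no ortho neighbour, so boron and then, after perborate oxidation of the C–B bond, the hydroxyl should enter meta to both OTf and OMe while the silyl and triflate groups stay intact.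

Step 2
Reactants: 4 5-hydroxy-3-methoxy-2-(trimethylsilyl)phenyl trifluoromethanesulfonate
Product: 5 3-methoxy-5-(methoxymethoxy)-2-(trimethylsilyl)phenyl trifluoromethanesulfonate
Conditions: MOMCl, iPr2NEt, CH2Cl2, 0 °C to rt
Reagents that add atoms: chloromethyl methyl ether, COCCl
Why: O-alkylation of the phenol (MOM ether formation) under amine base does not disturb the silyl triflate, whose silicon is meta to the hydroxyl, and the MOM group is chosen because it withstands fluoride at 125 °C and the Claisen step and can later be removed by dilute acid in the presence of an alkene.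

Step 3
Reactants: 5 3-methoxy-5-(methoxymethoxy)-2-(trimethylsilyl)phenyl trifluoromethanesulfonate; 6 (R)-2-methylbutanoic acid
Product: 8 (R)-1-[2-hydroxy-6-methoxy-4-(methoxymethoxy)phenyl]-2-methylbutan-1-one, via aryne 7 (not isolated)
Conditions: CsF (4 equiv), THF, 125 °C, sealed tube, 5 in 1.5-fold excess; aq. NH4Cl work-up
Reagents that add atoms: none
Why: Fluoride attacks silicon of 5 and expels triflate to give aryne 7, the caesium carboxylate of 6 adds through oxygen to the strained triple bond, the ortho-aryl anion so formed attacks the neighbouring ester carbonyl through a four-membered transition state, and opening of that adduct gives the chelated ortho-hydroxyaryl ketone, so that C4'–O and C5'–C(=O) form in one operation. The closest known reaction type is the fluoride-triggered insertion of arynes from ortho-silylaryl triflates into the C–O bond of carboxylic acids, an aryne O-arylation followed by an anionic ortho-Fries-type acyl shift. No ring is closed and no stereocentre is created. The regioselectivity needed, oxygen at the carbon distal to OMe and acyl at the carbon next to it, is secured by the inductively withdrawing methoxy group, which distorts the aryne so that the nucleophile enters meta to OMe and the carbanion develops ortho to it, while the more distant OMOM group has only a weak influence. The existing stereocentre is expected to survive because the acid reacts as a carboxylate that is not enolised, the acyl shift is intramolecular, and the product rests as a caesium phenoxide whose carbonyl is part of a vinylogous carboxylate.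

Step 4
Reactants: 8 (R)-1-[2-hydroxy-6-methoxy-4-(methoxymethoxy)phenyl]-2-methylbutan-1-one
Product: 9 (R)-1-[2-(allyloxy)-6-methoxy-4-(methoxymethoxy)phenyl]-2-methylbutan-1-one
Conditions: allyl alcohol, PPh3, DIAD, THF, 0 °C to rt
Reagents that add atoms: allyl alcohol (prop-2-en-1-ol), C=CCO
Why: Mitsunobu etherification alkylates the only free, hydrogen-bonded hydroxyl under neutral conditions, so no base is present that could enolise the ketone.

Step 5
Reactants: 9 (R)-1-[2-(allyloxy)-6-methoxy-4-(methoxymethoxy)phenyl]-2-methylbutan-1-one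
Product: 10 (R)-1-[3-allyl-2-hydroxy-6-methoxy-4-(methoxymethoxy)phenyl]-2-methylbutan-1-one
Conditions: 1,2-dichlorobenzene, 180 °C, argon
Reagents that add atoms: none
Why: In this aromatic Claisen rearrangement the [3,3] shift can end by re-aromatising enolisation only at C3', the one ortho carbon that bears hydrogen (the other carries the acyl group), and the restored hydrogen bond to the ketone drives the reaction in a neutral medium.

Step 6
Reactants: 10 (R)-1-[3-allyl-2-hydroxy-6-methoxy-4-(methoxymethoxy)phenyl]-2-methylbutan-1-one
Product: 11 (R)-1-(3-allyl-2,4-dihydroxy-6-methoxyphenyl)-2-methylbutan-1-one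
Conditions: 3 M aq. HCl, MeOH, 40 °C
Reagents that add atoms: none
Why: Acid-catalysed cleavage of the methoxymethyl acetal frees the C2' hydroxyl, and it is placed before metathesis because a terminal allyl group, unlike a prenyl group, should not cyclise onto the neighbouring phenols in dilute acid.

Step 7
Reactants: 11 (R)-1-(3-allyl-2,4-dihydroxy-6-methoxyphenyl)-2-methylbutan-1-one
Product: 12 (R)-1-[2,4-dihydroxy-6-methoxy-3-(3-methylbut-2-en-1-yl)phenyl]-2-methylbutan-1-one
Conditions: second-generation Grubbs catalyst (H2IMes)(PCy3)Cl2Ru=CHPh (5 mol %), 2-methyl-2-butene/CH2Cl2, 40 °C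
Reagents that add atoms: 2-methyl-2-butene, CC=C(C)C
Why: Olefin cross-metathesis with excess 2-methyl-2-butene exchanges the terminal CH2 for an isopropylidene group with loss of propene, a standard conversion of ortho-allyl phenols into prenyl phenols that tolerates free hydroxyls and the ketone.

Step 8
Reactants: 13 3-pentanone
Product: 14 3-(trimethylsilyloxy)pent-2-ene
Conditions: TMSOTf, Et3N, CH2Cl2, 0 °C
Reagents that add atoms: trimethylsilyl trifluoromethanesulfonate, C[Si](C)(C)OS(=O)(=O)C(F)(F)F
Why: Soft enolisation, in which TMSOTf silylates the carbonyl oxygen while Et3N removes an α-proton, gives the silyl enol ether, and the symmetric ketone allows only one regioisomer.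

Step 9
Reactants: 14 3-(trimethylsilyloxy)pent-2-ene
Product: 16 6-ethyl-4-hydroxy-5-methyl-2H-pyran-2-one, via diketo acid chloride 15 (not isolated)
Conditions: malonyl dichloride, Et2O, −78 °C to rt
Reagents that add atoms: malonyl dichloride, O=C(Cl)CC(=O)Cl
Why: In this silyl enol ether–malonyl dichloride pyranone synthesis, C-acylation at the enol carbon gives 15, whose ketone enol oxygen displaces the second chloride in a 6-exo-trig lactonisation, and tautomerisation gives the 4-hydroxypyran-2-one.

Step 10
Reactants: 16 6-ethyl-4-hydroxy-5-methyl-2H-pyran-2-one; 12 (R)-1-[2,4-dihydroxy-6-methoxy-3-(3-methylbut-2-en-1-yl)phenyl]-2-methylbutan-1-one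
Product: 19 6-ethyl-4-hydroxy-3-{[2,4-dihydroxy-6-methoxy-5-[(2R)-2-methylbutanoyl]-3-(3-methylbut-2-en-1-yl)phenyl]methyl}-5-methyl-2H-pyran-2-one, via Mannich base 17 (not isolated), via methylidene pyrandione 18 (not isolated)
Conditions: 16, Eschenmoser's salt (1.05 equiv), MeCN, rt; then 12, 70 °C
Reagents that add atoms: N,N-dimethylmethyleneiminium iodide (Eschenmoser's salt), C=[N+](C)C.[I-]
Why: A Mannich reaction at the nucleophilic C3 of the pyranone gives 17, which on warming loses dimethylamine to the doubly activated Michael acceptor 18, and this is captured by C1', the only unsubstituted ring carbon of 12, in a Friedel–Crafts-type conjugate addition (the methylene-bridging tactic used for acylphloroglucinol–pyranone and dimeric acylphloroglucinol structures), with dimethylammonium iodide as the only acid present so that the prenyl group and the α-stereocentre are not endangered.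

Compound list
1 | 3-methoxy-2-(trimethylsilyl)phenyl trifluoromethanesulfonate | COc1cccc(OS(=O)(=O)C(F)(F)F)c1[Si](C)(C)C | starting material
2 | bis(pinacolato)diboron | CC1(C)OB(OC1(C)C)B1OC(C)(C)C(C)(C)O1 | starting material
3 | 3-methoxy-5-(4,4,5,5-tetramethyl-1,3,2-dioxaborolan-2-yl)-2-(trimethylsilyl)phenyl trifluoromethanesulfonate | COc1cc(B2OC(C)(C)C(C)(C)O2)cc(OS(=O)(=O)C(F)(F)F)c1[Si](C)(C)C | intermediate (not isolated)
4 | 5-hydroxy-3-methoxy-2-(trimethylsilyl)phenyl trifluoromethanesulfonate | COc1cc(O)cc(OS(=O)(=O)C(F)(F)F)c1[Si](C)(C)C | intermediate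
5 | 3-methoxy-5-(methoxymethoxy)-2-(trimethylsilyl)phenyl trifluoromethanesulfonate | COCOc1cc(OC)c([Si](C)(C)C)c(OS(=O)(=O)C(F)(F)F)c1 | intermediate
6 | (R)-2-methylbutanoic acid | OC(=O)[C@H](C)CC | starting material
7 | 3-methoxy-5-(methoxymethoxy)benzyne (1-methoxy-5-(methoxymethoxy)cyclohexa-1,5-dien-3-yne) | COC1=CC(OCOC)=CC#C1 | intermediate (not isolated)
8 | (R)-1-[2-hydroxy-6-methoxy-4-(methoxymethoxy)phenyl]-2-methylbutan-1-one | COCOc1cc(O)c(C(=O)[C@H](C)CC)c(OC)c1 | intermediate
9 | (R)-1-[2-(allyloxy)-6-methoxy-4-(methoxymethoxy)phenyl]-2-methylbutan-1-one | C=CCOc1cc(OCOC)cc(OC)c1C(=O)[C@H](C)CC | intermediate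
10 | (R)-1-[3-allyl-2-hydroxy-6-methoxy-4-(methoxymethoxy)phenyl]-2-methylbutan-1-one | C=CCc1c(OCOC)cc(OC)c(C(=O)[C@H](C)CC)c1O | intermediate
11 | (R)-1-(3-allyl-2,4-dihydroxy-6-methoxyphenyl)-2-methylbutan-1-one | C=CCc1c(O)cc(OC)c(C(=O)[C@H](C)CC)c1O | intermediate
12 | (R)-1-[2,4-dihydroxy-6-methoxy-3-(3-methylbut-2-en-1-yl)phenyl]-2-methylbutan-1-one | CC(C)=CCc1c(O)cc(OC)c(C(=O)[C@H](C)CC)c1O | intermediate
13 | 3-pentanone | CCC(=O)CC | starting material
14 | 3-(trimethylsilyloxy)pent-2-ene (mixture of double-bond isomers) | CC=C(CC)O[Si](C)(C)C | intermediate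
15 | 4-methyl-3,5-dioxoheptanoyl chloride (racemic, enolisable) | CCC(=O)C(C)C(=O)CC(=O)Cl | intermediate (not isolated)
16 | 6-ethyl-4-hydroxy-5-methyl-2H-pyran-2-one | CCc1oc(=O)cc(O)c1C | intermediate
17 | 3-[(dimethylamino)methyl]-6-ethyl-4-hydroxy-5-methyl-2H-pyran-2-one (present as its hydroiodide) | CCc1oc(=O)c(CN(C)C)c(O)c1C | intermediate (not isolated)
18 | 6-ethyl-5-methyl-3-methylidene-2H-pyran-2,4(3H)-dione | CCC1=C(C)C(=O)C(=C)C(=O)O1 | intermediate (not isolated)
19 | 6-ethyl-4-hydroxy-3-{[2,4-dihydroxy-6-methoxy-5-[(2R)-2-methylbutanoyl]-3-(3-methylbut-2-en-1-yl)phenyl]methyl}-5-methyl-2H-pyran-2-one | CCc1oc(=O)c(Cc2c(O)c(CC=C(C)C)c(O)c(C(=O)[C@H](C)CC)c2OC)c(O)c1C | target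

Total step count: 10. Longest linear sequence: 8 steps (steps 1–7 and 10); the pyranone arm is 3 steps (8–10).

Steps most likely to fail

Step 3. The aryl anion may be protonated before the hindered, α-branched acyl group has shifted, so that plain O-arylation to the aryl ester takes over, and the stereocentre may partly racemise during prolonged heating. The fallback leaves the route at 6 and returns at 8, building the ketone by electrophilic acylation instead. Acid 6 is converted with oxalyl chloride and catalytic DMF into (R)-2-methylbutanoyl chloride F1. F1 acylates commercial 5-methoxyresorcinol (COc1cc(O)cc(O)c1) under AlCl3 in CH2Cl2/nitromethane at 0 °C (Friedel–Crafts acylation). After removal of the 2,6-dihydroxy-4-methoxy regioisomer this should give (R)-1-(2,4-dihydroxy-6-methoxyphenyl)-2-methylbutan-1-one F2. MOMCl/iPr2NEt then etherifies the hydroxyl para to the acyl group, which is not hydrogen-bonded, and returns to 8.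

Step 10. Methylidene pyrandione 18 may be intercepted by a second molecule of 16 (methylene-bis-pyranone), or it may add across the prenyl double bond as a heterodiene before the hindered arene carbon reacts. The fallback leaves at 12 and returns at 19, moving the electrophilic role to the arene. Phenol 12 is aminomethylated at its only free ring carbon with Eschenmoser's salt in CH2Cl2 to give (R)-1-[5-[(dimethylamino)methyl]-2,4-dihydroxy-6-methoxy-3-(3-methylbut-2-en-1-yl)phenyl]-2-methylbutan-1-one F3. MeI quaternises the amine to [2,4-dihydroxy-6-methoxy-5-[(2R)-2-methylbutanoyl]-3-(3-methylbut-2-en-1-yl)phenyl]-N,N,N-trimethylmethanaminium iodide F4. Warming F4 with 16 and NaOAc in MeCN expels trimethylamine to give the ortho-quinone methide (R)-3-hydroxy-5-methoxy-4-(2-methylbutanoyl)-6-methylidene-2-(3-methylbut-2-en-1-yl)cyclohexa-2,4-dien-1-one F5, to which C3 of the pyranone adds in a Michael reaction, giving 19.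

Step 5. At 180 °C the allyl group may travel through the acyl-bearing carbon to the para position C1', the ether may fragment back to 8, or the ketone may partly racemise. The fallback leaves at 8 and returns at 12, bypassing steps 4 to 7 by replacing the sigmatropic shift with halogenation and cross-coupling. BnMe3N+ ICl2− with CaCO3 in CH2Cl2/MeOH is expected to iodinate 8 ortho to the hydrogen-bonded hydroxyl, as it does 2-hydroxy-4,6-dialkoxyacetophenones, giving (R)-1-[2-hydroxy-3-iodo-6-methoxy-4-(methoxymethoxy)phenyl]-2-methylbutan-1-one F6. Stille coupling with tributyl(3-methylbut-2-en-1-yl)stannane under Pd(PPh3)4 in DMF at 80 °C should give (R)-1-[2-hydroxy-6-methoxy-4-(methoxymethoxy)-3-(3-methylbut-2-en-1-yl)phenyl]-2-methylbutan-1-one F7. Brief treatment with HCl in MeOH at rt removes the MOM group and gives 12.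

Further compounds
F1 | step 3 | (R)-2-methylbutanoyl chloride | ClC(=O)[C@H](C)CC
F2 | step 3 | (R)-1-(2,4-dihydroxy-6-methoxyphenyl)-2-methylbutan-1-one | COc1cc(O)cc(O)c1C(=O)[C@H](C)CC
F3 | step 10 | (R)-1-[5-[(dimethylamino)methyl]-2,4-dihydroxy-6-methoxy-3-(3-methylbut-2-en-1-yl)phenyl]-2-methylbutan-1-one | CC(C)=CCc1c(O)c(CN(C)C)c(OC)c(C(=O)[C@H](C)CC)c1O
F4 | step 10 | [2,4-dihydroxy-6-methoxy-5-[(2R)-2-methylbutanoyl]-3-(3-methylbut-2-en-1-yl)phenyl]-N,N,N-trimethylmethanaminium iodide | CC(C)=CCc1c(O)c(C[N+](C)(C)C)c(OC)c(C(=O)[C@H](C)CC)c1O.[I-]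
F5 | step 10 | (R)-3-hydroxy-5-methoxy-4-(2-methylbutanoyl)-6-methylidene-2-(3-methylbut-2-en-1-yl)cyclohexa-2,4-dien-1-one | C=C1C(=O)C(CC=C(C)C)=C(O)C(C(=O)[C@H](C)CC)=C1OC
F6 | step 5 | (R)-1-[2-hydroxy-3-iodo-6-methoxy-4-(methoxymethoxy)phenyl]-2-methylbutan-1-one | COCOc1cc(OC)c(C(=O)[C@H](C)CC)c(O)c1I
F7 | step 5 | (R)-1-[2-hydroxy-6-methoxy-4-(methoxymethoxy)-3-(3-methylbut-2-en-1-yl)phenyl]-2-methylbutan-1-one | COCOc1cc(OC)c(C(=O)[C@H](C)CC)c(O)c1CC=C(C)C
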